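The target carries its enone as an acyl group on C8 of the benzo ring (ring A), flanked by the pyran oxygen O1. This aryl–C(=O)–vinyl array is cut on both sides of the carbonyl carbon: a C8 bromide supplies the aryl part, carbon monoxide the ketone carbon, and 4-acetoxystyrene the Cα=Cβ–aryl part. One palladium-catalysed carbonylative Heck coupling thus forms C8–C(=O) and C(=O)–Cα and sets the E alkene, leaving the C3 stereocentre untouched. The coupling partner is (S)-8-bromo-5-methoxy-2,2-dimethylchroman-3-yl acetate, reached from 2-bromo-5-methoxyphenol by a propargyl ether Claisen route, asymmetric epoxidation and hydride opening.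

Key step: step 6

Remark: the (S,S)-configured manganese salen complex is assumed to give the (3S,4S)-epoxide, the sense it shows with other 2,2-dimethyl-2H-chromenes; the C3–O bond made there is never broken afterwards.

Step 1
Reactants: 1 2-bromo-5-methoxyphenol; 2 3-chloro-3-methylbut-1-yne
Product: 3 1-bromo-4-methoxy-2-[(2-methylbut-3-yn-2-yl)oxy]benzene
Conditions: K2CO3, KI (cat.), CuI (cat.), acetone, reflux
Reagents that add atoms: none
Why: Copper-assisted Williamson-type O-propargylation: the chloride ionises through a copper acetylide/allenylidene and the phenoxide of 1, the only nucleophile present, captures the tertiary propargylic carbon.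

Step 2
Reactants: 3 1-bromo-4-methoxy-2-[(2-methylbut-3-yn-2-yl)oxy]benzene
Product: 6 8-bromo-5-methoxy-2,2-dimethyl-2H-chromene, via allenylphenol 4 (not isolated), via ortho-quinone methide 5 (not isolated)
Conditions: N,N-diethylaniline, 185 °C
Reagents that add atoms: none
Why: Aromatic propargyl Claisen rearrangement: the [3,3] shift can only reach the free ortho carbon between the two oxygens because bromine blocks the other one, and tautomerisation, a 1,5-hydrogen shift and oxa-6π electrocyclisation then close the pyran ring to the 2,2-dimethylchromene.

Step 3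
Reactants: 6 8-bromo-5-methoxy-2,2-dimethyl-2H-chromene
Product: 7 (3S,4S)-8-bromo-3,4-epoxy-5-methoxy-2,2-dimethylchroman
Conditions: (S,S)-N,N′-bis(3,5-di-tert-butylsalicylidene)-1,2-cyclohexanediaminomanganese chloride (5 mol%), 4-phenylpyridine N-oxide, aq. NaOCl (pH 11.3), CH2Cl2, 0 °C
Reagents that add atoms: sodium hypochlorite, [Na+].[O-]Cl
Why: Jacobsen–Katsuki epoxidation, for which conjugated cis-olefins locked in a 2,2-dimethyl-2H-chromene are among the best substrates: the chiral oxomanganese salen species adds oxygen to one face of C3=C4 and so sets C3 and C4 together (both S), the acid-labile epoxide being carried on crude after filtration through basic alumina.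

Step 4
Reactants: 7 (3S,4S)-8-bromo-3,4-epoxy-5-methoxy-2,2-dimethylchroman
Product: 8 (S)-8-bromo-5-methoxy-2,2-dimethylchroman-3-ol
Conditions: LiBHEt3 (1.5 equiv), THF, 0 °C to rt; H2O
Reagents that add atoms: none
Why: Regioselective SN2 epoxide opening by a nucleophilic borohydride: hydride attacks the benzylic C4, since C3 is neopentyl-like next to the quaternary C2, so the C3–O bond and its S configuration stay untouched while the C4 stereocentre disappears, and the aryl bromide should be inert to LiBHEt3 at this temperature.

Step 5
Reactants: 8 (S)-8-bromo-5-methoxy-2,2-dimethylchroman-3-ol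
Product: 9 (S)-8-bromo-5-methoxy-2,2-dimethylchroman-3-yl acetate
Conditions: Ac2O, pyridine, 4-(dimethylamino)pyridine (cat.), CH2Cl2, rt
Reagents that add atoms: acetic anhydride, CC(=O)OC(C)=O
Why: Nucleophile-catalysed acylation of the hindered secondary alcohol, with no bond to C3 broken, masks the OH that could otherwise trap the aroylpalladium intermediate of step 6.

Step 6
Reactants: 9 (S)-8-bromo-5-methoxy-2,2-dimethylchroman-3-yl acetate; 10 carbon monoxide; 11 4-acetoxystyrene
Product: 12 (S,E)-4-[3-(3-acetoxy-5-methoxy-2,2-dimethylchroman-8-yl)-3-oxoprop-1-en-1-yl]phenyl acetate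
Conditions: Pd(OAc)2 (5 mol%), 4,5-bis(diphenylphosphino)-9,9-dimethylxanthene (Xantphos, 7.5 mol%), Et3N (3 equiv), CO (10 bar), 11 (2 equiv), 1,4-dioxane, 100 °C
Reagents that add atoms: none
Why: Pd(OAc)2 is reduced in the flask to zerovalent palladium, which inserts into the C8–Br bond of 9; CO insertion gives an aroylpalladium bromide, 11 inserts into its Pd–acyl bond with the acyl group on the terminal CH2 and palladium on the benzylic carbon, and syn β-hydride elimination releases the E enone while Et3N takes up HBr and returns zerovalent palladium. The closest known reaction type is the palladium-catalysed carbonylative Heck coupling (carbonylative vinylation) of aryl halides with styrenes to chalcones. No ring is closed and no stereocentre is made; C3 is remote from the reacting carbon, is not enolisable and should pass through unchanged. The selectivity that matters is CO insertion ahead of alkene insertion, since the reverse order gives the stilbene of direct Heck arylation; CO pressure, the electron-rich aryl group (O1 ortho and OMe para to C8), which migrates readily onto CO, and the wide-bite-angle diphosphine, which keeps palladium active under CO, should secure it. Regiochemistry follows from formation of the stabilised benzylic palladium species, and E geometry from syn elimination through the less hindered rotamer. Both acetates are kept because a free phenol or alcohol could intercept the aroylpalladium as an ester.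

Step 7
Reactants: 12 (S,E)-4-[3-(3-acetoxy-5-methoxy-2,2-dimethylchroman-8-yl)-3-oxoprop-1-en-1-yl]phenyl acetate
Product: 13 (S,E)-1-(3-hydroxy-5-methoxy-2,2-dimethylchroman-8-yl)-3-(4-hydroxyphenyl)prop-2-en-1-one
Conditions: K2CO3 (2 equiv), MeOH, rt; aq. NH4Cl
Reagents that add atoms: none
Why: Base-mediated transesterification (methanolysis) of the aryl and the secondary alkyl acetate: the 4-phenoxide formed first deactivates the enone towards conjugate addition of methoxide, there is no ortho-hydroxyl on ring A to close a flavanone, and C3 carries no acidic hydrogen, so the S centre and the E alkene should survive.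

Compound list
1 | 2-bromo-5-methoxyphenol | COc1ccc(Br)c(O)c1 | starting material
2 | 3-chloro-3-methylbut-1-yne | CC(C)(Cl)C#C | starting material
3 | 1-bromo-4-methoxy-2-[(2-methylbut-3-yn-2-yl)oxy]benzene | COc1ccc(Br)c(OC(C)(C)C#C)c1 | intermediate
4 | 6-bromo-3-methoxy-2-(3-methylbuta-1,2-dien-1-yl)phenol (allenylphenol, not isolated) | COc1ccc(Br)c(O)c1C=C=C(C)C | intermediate
5 | 2-bromo-5-methoxy-6-(3-methylbut-2-en-1-ylidene)cyclohexa-2,4-dien-1-one (ortho-quinone methide, not isolated) | COC1=CC=C(Br)C(=O)C1=CC=C(C)C | intermediate
6 | 8-bromo-5-methoxy-2,2-dimethyl-2H-chromene | COc1ccc(Br)c2OC(C)(C)C=Cc12 | intermediate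
7 | (3S,4S)-8-bromo-3,4-epoxy-5-methoxy-2,2-dimethylchroman | COc1ccc(Br)c2OC(C)(C)[C@H]3O[C@H]3c12 | intermediate
8 | (S)-8-bromo-5-methoxy-2,2-dimethylchroman-3-ol | COc1ccc(Br)c2c1C[C@H](O)C(C)(C)O2 | intermediate
9 | (S)-8-bromo-5-methoxy-2,2-dimethylchroman-3-yl acetate | COc1ccc(Br)c2c1C[C@H](OC(C)=O)C(C)(C)O2 | intermediate
10 | carbon monoxide | [C-]#[O+] | starting material
11 | 4-acetoxystyrene | C=Cc1ccc(OC(C)=O)cc1 | starting material
12 | (S,E)-4-[3-(3-acetoxy-5-methoxy-2,2-dimethylchroman-8-yl)-3-oxoprop-1-en-1-yl]phenyl acetate | COc1ccc(C(=O)/C=C/c2ccc(OC(C)=O)cc2)c2c1C[C@H](OC(C)=O)C(C)(C)O2 | intermediate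
13 | (S,E)-1-(3-hydroxy-5-methoxy-2,2-dimethylchroman-8-yl)-3-(4-hydroxyphenyl)prop-2-en-1-one | COc1ccc(C(=O)/C=C/c2ccc(O)cc2)c2c1C[C@H](O)C(C)(C)O2 | target

Total step count: 7
Longest linear sequence: 7 steps (1 to 13)

Steps most likely to fail

1. Step 6 (carbonylative Heck coupling). Oxidative addition of the electron-rich, ortho-oxygenated bromide may stall under CO, or alkene insertion may run ahead of CO insertion so that direct arylation of the styrene takes over; the styrene may also polymerise at the reaction temperature. Fallback: setting out from 9, a Stille coupling with tributyl(1-ethoxyvinyl)stannane (Pd(PPh3)4, toluene, 100 °C) should give (S)-8-(1-ethoxyvinyl)-5-methoxy-2,2-dimethylchroman-3-yl acetate F1. Dilute HCl in THF at rt should hydrolyse the enol ether to (S)-8-acetyl-5-methoxy-2,2-dimethylchroman-3-yl acetate F2. A Claisen–Schmidt condensation of F2 with 4-hydroxybenzaldehyde (KOH, EtOH, 50 °C), in which the C3 acetate is saponified in the same flask, comes back to the route at 13.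

2. Step 3 (asymmetric epoxidation). Facial discrimination by the salen complex may be incomplete on this 5,8-disubstituted chromene, or the electron-rich benzylic epoxide may open during work-up. Fallback: setting out from 6, buffered epoxidation with mCPBA (NaHCO3, CH2Cl2, 0 °C) should give racemic cis-8-bromo-3,4-epoxy-5-methoxy-2,2-dimethylchroman F3. A Meinwald rearrangement (ZnI2 cat., CH2Cl2; ionisation at C4, then 1,2-hydride shift from C3) should give 8-bromo-5-methoxy-2,2-dimethylchroman-3-one F4. CBS reduction with (R)-1-methyl-3,3-diphenyltetrahydro-1H,3H-pyrrolo[1,2-c][1,3,2]oxazaborole and BH3·SMe2 (THF, −20 °C), with the quaternary C2 as the large group and the benzylic C4H2 as the small one, should deliver the S alcohol and come back to the route at 8. The stereocentre is then set by reagent-controlled ketone reduction, and step 4 is bypassed as well.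

3. Step 4 (hydride opening). Hydride may be delivered to C3 in place of C4, lithium-ion-promoted rearrangement of the epoxide to the ketone may erode the enantiomeric purity through its reduction, or hydrodebromination may occur at C8. Fallback: setting out from 7, a single-electron opening with Cp2TiCl (from Cp2TiCl2 and Zn dust; trivalent titanium) and 1,4-cyclohexadiene in THF at rt should cleave the benzylic C4–O bond homolytically. The C4 radical takes hydrogen from the diene and the C3–O bond stays intact, so the sequence comes back to the route at 8 without a new compound.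

Further compounds
F1 | step 6 | (S)-8-(1-ethoxyvinyl)-5-methoxy-2,2-dimethylchroman-3-yl acetate | COc1ccc(C(=C)OCC)c2c1C[C@H](OC(C)=O)C(C)(C)O2
F2 | step 6 | (S)-8-acetyl-5-methoxy-2,2-dimethylchroman-3-yl acetate | COc1ccc(C(C)=O)c2c1C[C@H](OC(C)=O)C(C)(C)O2
F3 | step 3 | racemic cis-8-bromo-3,4-epoxy-5-methoxy-2,2-dimethylchroman | COc1ccc(Br)c2OC(C)(C)C3OC3c12
F4 | step 3 | 8-bromo-5-methoxy-2,2-dimethylchroman-3-one | COc1ccc(Br)c2c1CC(=O)C(C)(C)O2
F0 | step 4 | none | none
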